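The target is C2-symmetric about the C3–C3'' bond, so both chroman-4-one rings (ring C and its twin) are cut at O1–C2 and C4–C4a. This leaves two arene units and a 2,3-bis(anisylmethyl)succinyl core that folds into a cis-fused dilactone: each lactone C=O is the future C4 of one ring, and its alkyl oxygen is the leaving group on the future C2 of the other. In one pot, an ortho-oxygenated arylcerium acylates both lactones, and acid then removes the phenol protecting groups and closes both pyranone rings. The C3/C3'' centres come from an asymmetric hydrogenation; the C2/C2'' centres are set trans by the ring closure.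

Key step: step 6

Remark on the chemistry (assumption): the sense of induction in step 2 is assumed to follow that of α-arylidene succinic acids with bis(phospholane) ligands; both ligand antipodes are commercial, so the (S,S) acid is accessible either way. Atom labels follow flavanone numbering (O1, C2, C3, C4, C4a; doubly primed for the second unit).

Step 1
Reactants: 1 4-methoxybenzaldehyde (2 equiv); 2 diethyl succinate
Product: 3 (2E,3E)-2,3-bis(4-methoxybenzylidene)succinic acid
Conditions: NaOEt (2.5 equiv), EtOH, reflux; then aq NaOH, reflux; then aq HCl
Reagents that add atoms: sodium hydroxide (aqueous, supplies a carboxyl oxygen on saponification), [Na+].[OH-]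
Why: Stobbe condensation run twice in one pot, each succinate α-carbon condensing with the aldehyde to give the thermodynamically preferred E alkene (aryl trans to CO2H), after which saponification frees the diacid.

Step 2
Reactants: 3 (2E,3E)-2,3-bis(4-methoxybenzylidene)succinic acid
Product: 4 (2S,3S)-2,3-bis(4-methoxybenzyl)succinic acid
Conditions: H2 (10 bar), [Rh(cod)((R,R)-Me-BPE)]OTf (1 mol %), NaOMe (10 mol %), MeOH, 25 °C
Reagents that add atoms: none
Why: Rhodium-bisphosphine asymmetric hydrogenation of an α-arylidene succinic acid (itaconate-type, the neighbouring carboxylate chelating rhodium) applied to both alkenes in turn, the catalyst setting each new centre so that the C2-symmetric (S,S) acid should dominate, while the minor meso acid cannot close to a cis-fused dilactone and should be purged in step 3.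

Step 3
Reactants: 4 (2S,3S)-2,3-bis(4-methoxybenzyl)succinic acid
Product: 5 (1R,4R,5R,8R)-4,8-bis(4-methoxyphenyl)-3,7-dioxabicyclo[3.3.0]octane-2,6-dione
Conditions: DDQ (2.4 equiv), 1,4-dioxane, 80 °C
Reagents that add atoms: none
Why: DDQ oxidative lactonisation, in which hydride abstraction from each p-methoxybenzylic CH2 gives a cation that is captured by the carboxyl group on the other succinate carbon as a γ-lactone, the cis ring fusion being dictated by the S,S centres and the aryl groups expected on the exo face (their configuration is not critical because step 6 resets it).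

Step 4
Reactants: 6 5-methoxyresorcinol
Product: 7 4-bromo-5-methoxybenzene-1,3-diol
Conditions: NBS (1.0 equiv), MeCN, −30 °C
Reagents that add atoms: N-bromosuccinimide, O=C1CCC(=O)N1Br
Why: Electrophilic aromatic bromination para to a free hydroxyl, as in the 4-bromination of resorcinol; the two such positions are equivalent by symmetry and only the carbon between the two hydroxyls competes.

Step 5
Reactants: 7 4-bromo-5-methoxybenzene-1,3-diol
Product: 8 2-bromo-1-methoxy-3,5-bis(methoxymethoxy)benzene
Conditions: MOMCl (2.5 equiv), iPr2NEt, CH2Cl2, 0 °C to rt
Reagents that add atoms: chloromethyl methyl ether, COCCl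
Why: O-alkylation of both phenols (MOM protection); the acetals tolerate the organometallic stage and are cleaved in the acid stage of step 6.

Step 6
Reactants: 8 2-bromo-1-methoxy-3,5-bis(methoxymethoxy)benzene (2.4 equiv); 5 (1R,4R,5R,8R)-4,8-bis(4-methoxyphenyl)-3,7-dioxabicyclo[3.3.0]octane-2,6-dione
Product: 12 4',4''',5,5''-tetramethylchamaejasmin, via aryllithium 9 (not isolated), via aryldichlorocerium 10 (not isolated), via bis-lactol 11 (not isolated)
Conditions: 8, n-BuLi, THF, −78 °C; CeCl3, −78 °C; then 5, −78 to −30 °C; then 3 M HCl in MeOH, −30 to 40 °C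
Reagents that add atoms: none
Why: Bromine–lithium exchange and transmetalation give a weakly basic, oxophilic arylcerium that adds once to each lactone carbonyl of 5 and stops at the lactolate (the aryl-metal/lactone addition used for aryl C-glycosides), which forms both C4–C4a bonds. Methanolic HCl then cleaves the four MOM ethers and opens each lactol to a 2'-hydroxyaryl β-hydroxy ketone, whose p-anisyl benzylic C–O bond ionises and is captured by the ortho phenol, which forms both O1–C2 bonds (the acid cyclodehydration of 2'-hydroxy aldols to flavanones). Each pyranone ring closes by 6-exo-tet attack of the phenol oxygen on the benzylic carbon of its own half (the crossed closure would be a 7-membered ring), so each lactone C=O ends as C4 of one ring while its alkyl oxygen departs from C2 of the other. C3 and C3'' are carried unchanged from the succinate carbons of 5; the new C2 and C2'' centres are set by substrate control, the ring closing with the anisyl group equatorial and trans to the C3 substituent (net inversion at the lactone benzylic carbon, and also the thermodynamic outcome of reversible ionisation). The step needs carbon acylation before oxygen alkylation of the arene, secured by introducing the arene as a carbanion at the carbon between OMe and OMOM, and it needs C3 to survive, secured by the non-basic cerium reagent and by ring closure outrunning elimination to the chalcone. A half that does eliminate should reclose either to the same ring or into a meso-type diastereomer that chromatography removes, so the enantiomeric purity of the C2-symmetric product is protected.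

Compound list
1 | 4-methoxybenzaldehyde | COc1ccc(C=O)cc1 | starting material
2 | diethyl succinate | CCOC(=O)CCC(=O)OCC | starting material
3 | (2E,3E)-2,3-bis(4-methoxybenzylidene)succinic acid | COc1ccc(/C=C(/C(=O)O)\C(C(=O)O)=C/c2ccc(OC)cc2)cc1 | intermediate
4 | (2S,3S)-2,3-bis(4-methoxybenzyl)succinic acid | OC(=O)[C@@H](Cc1ccc(OC)cc1)[C@H](Cc1ccc(OC)cc1)C(=O)O | intermediate
5 | (1R,4R,5R,8R)-4,8-bis(4-methoxyphenyl)-3,7-dioxabicyclo[3.3.0]octane-2,6-dione (cis-fused dilactone, both aryl groups exo) | O=C1O[C@@H](c2ccc(OC)cc2)[C@H]2[C@@H]1[C@H](c1ccc(OC)cc1)OC2=O | intermediate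
6 | 5-methoxyresorcinol (5-methoxybenzene-1,3-diol) | COc1cc(O)cc(O)c1 | starting material
7 | 4-bromo-5-methoxybenzene-1,3-diol | COc1cc(O)cc(O)c1Br | intermediate
8 | 2-bromo-1-methoxy-3,5-bis(methoxymethoxy)benzene | COCOc1cc(OC)c(Br)c(OCOC)c1 | intermediate
9 | [2-methoxy-4,6-bis(methoxymethoxy)phenyl]lithium | [Li]c1c(OC)cc(OCOC)cc1OCOC | intermediate
10 | dichloro[2-methoxy-4,6-bis(methoxymethoxy)phenyl]cerium | COCOc1cc(OC)c([Ce](Cl)Cl)c(OCOC)c1 | intermediate
11 | cis-fused 2,6-bis[2-methoxy-4,6-bis(methoxymethoxy)phenyl]-4,8-bis(4-methoxyphenyl)-3,7-dioxabicyclo[3.3.0]octane-2,6-diol (bis-lactol; four ring stereocentres as in 5, hemiketal carbons unassigned) | OC1(c3c(OC)cc(OCOC)cc3OCOC)O[C@@H](c3ccc(OC)cc3)[C@H]2[C@@H]1[C@H](c1ccc(OC)cc1)OC2(O)c1c(OC)cc(OCOC)cc1OCOC | intermediate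
12 | 4',4''',5,5''-tetramethylchamaejasmin, the (2S,3R,2''S,3''R)-3,3''-biflavanone with 5-OMe, 7-OH and 4'-OMe on each unit | COc1ccc([C@H]2Oc3cc(O)cc(OC)c3C(=O)[C@@H]2[C@H]2C(=O)c3c(OC)cc(O)cc3O[C@@H]2c2ccc(OC)cc2)cc1 | target

Total step count: 6. Longest linear sequence: 4 steps (steps 1, 2, 3 and 6).

Steps most likely to fail

Step 6. Three processes could go wrong: deprotonation of the lactone α-carbons by the aryl-metal instead of carbonyl addition; loss of a proton from the benzylic cation in the acid stage (elimination to the α-substituted chalcone), which would erase C3 in that half; and incomplete acetal cleavage. The fallback sets out from 4 and separates acylation from C–O bond formation. Diacid 4 would be coupled with N,O-dimethylhydroxylamine to the bis(N-methoxy-N-methyl amide) F1. Aryllithium 9 (from 8) would add to F1 to give the bis-MOM-protected diketone F2, a stage with no enolisable lactone and no benzylic leaving group. Methanolic HCl would free the tetraphenol diketone F3. DDQ in dioxane would then effect oxidative cyclisation of each 2'-hydroxydihydrochalcone half (benzylic hydride abstraction, capture by the ortho phenol, trans ring closure under control of C3), returning to the route at 12.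

Step 3. Hydride abstraction from a mono-methoxy arene may be sluggish, and the benzylic cation may lose the α-proton (dehydrogenation back to the arylidene acid) instead of being captured by the carboxyl group. The fallback sets out from 4 and replaces hydride abstraction by radical C–H bromination. Esterification (MeOH, H2SO4 cat.) would give the dimethyl ester F4. Wohl–Ziegler bromination (NBS, AIBN, PhCF3, 80 °C) would give the bis(benzylic bromide) F5. On heating, or with AgOTf, F5 should lactonise through its labile p-methoxybenzylic bromides with loss of bromomethane, returning to the route at 5.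

Step 4. Bromination may occur at the carbon between the two hydroxyls, and the very electron-rich ring may be brominated twice. The fallback sets out from 6 and steers the electrophile by steric bulk. Silylation (TIPSCl, imidazole, DMF) would give 1-methoxy-3,5-bis(triisopropylsilyloxy)benzene F6, in which the carbon between the two silyloxy groups is shielded. NBS would then brominate between OMe and OTIPS to give 2-bromo-1-methoxy-3,5-bis(triisopropylsilyloxy)benzene F7. TBAF would remove the silyl groups, returning to the route at 7.

Further compounds
F1 | step 6 | (2S,3S)-N,N'-dimethoxy-N,N'-dimethyl-2,3-bis(4-methoxybenzyl)succinamide | CON(C)C(=O)[C@@H](Cc1ccc(OC)cc1)[C@H](Cc1ccc(OC)cc1)C(=O)N(C)OC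
F2 | step 6 | (2S,3S)-2,3-bis(4-methoxybenzyl)-1,4-bis[2-methoxy-4,6-bis(methoxymethoxy)phenyl]butane-1,4-dione | COCOc1cc(OC)c(C(=O)[C@@H](Cc2ccc(OC)cc2)[C@H](Cc2ccc(OC)cc2)C(=O)c2c(OC)cc(OCOC)cc2OCOC)c(OCOC)c1
F3 | step 6 | (2S,3S)-1,4-bis(2,4-dihydroxy-6-methoxyphenyl)-2,3-bis(4-methoxybenzyl)butane-1,4-dione | Oc1cc(O)c(C(=O)[C@@H](Cc2ccc(OC)cc2)[C@H](Cc2ccc(OC)cc2)C(=O)c2c(OC)cc(O)cc2O)c(OC)c1
F4 | step 3 | dimethyl (2S,3S)-2,3-bis(4-methoxybenzyl)succinate | COC(=O)[C@@H](Cc1ccc(OC)cc1)[C@H](Cc1ccc(OC)cc1)C(=O)OC
F5 | step 3 | dimethyl 2,3-bis[bromo(4-methoxyphenyl)methyl]succinate (succinate carbons as in 4, benzylic carbons unassigned) | COC(=O)[C@@H](C(Br)c1ccc(OC)cc1)[C@H](C(Br)c1ccc(OC)cc1)C(=O)OC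
F6 | step 4 | 1-methoxy-3,5-bis(triisopropylsilyloxy)benzene | COc1cc(O[Si](C(C)C)(C(C)C)C(C)C)cc(O[Si](C(C)C)(C(C)C)C(C)C)c1
F7 | step 4 | 2-bromo-1-methoxy-3,5-bis(triisopropylsilyloxy)benzene | COc1cc(O[Si](C(C)C)(C(C)C)C(C)C)cc(O[Si](C(C)C)(C(C)C)C(C)C)c1Br
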